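Ring C is disconnected at C3–C4 and at O1–C8a. Because O1 is attached to ring A carbon C8a, ortho to the C4 acyl carbon, it can arrive as the enolate oxygen of a ring B ketone and displace a fluoride that the C4 carbonyl activates. In one operation the lithium enolate of an α-(methoxymethoxy) ketone carrying the bis-MOM 5-prenylcatechol ring B is C-acylated by a 2-fluoro-6-(methoxymethoxy)-4-(prenyloxy)benzoyl imidazole, and the diketonate closes the pyranone by intramolecular SNAr, with O3 already in place. A Claisen shift then moves the O7 prenyl group to C8 as the 1,1-dimethylallyl unit, and the MOM groups are removed.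

Key step: step 10

Remark: the target has no stereocentre; its C8 substituent is 2-methylbut-3-en-2-yl (1,1-dimethylallyl), the group that allylic inversion of an O7 3-methylbut-2-enyl (prenyl) ether delivers, and tributyl(3-methylbut-2-en-1-yl)stannane is taken as a purchased reagent.

Step 1
Reactants: 1 5-fluororesorcinol
Product: 3 2-fluoro-4,6-dihydroxybenzaldehyde, via aryl iminium chloride 2 (not isolated)
Conditions: POCl3, DMF, MeCN, 0 °C to rt; then H2O, 50 °C
Reagents that add atoms: N,N-dimethylformamide, CN(C)C=O (formyl carbon); water, O (carbonyl oxygen)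
Why: Vilsmeier–Haack formylation should occur at the ring carbon para to one hydroxyl and ortho to the other (next to fluorine), the usual site in 5-substituted resorcinols because the position between the two hydroxyls is more hindered, and hydrolysis of iminium salt 2 releases the aldehyde.

Step 2
Reactants: 3 2-fluoro-4,6-dihydroxybenzaldehyde; 4 prenyl bromide (1-bromo-3-methylbut-2-ene)
Product: 5 2-fluoro-6-hydroxy-4-(3-methylbut-2-en-1-yloxy)benzaldehyde
Conditions: K2CO3 (1.05 equiv), acetone, rt
Reagents that add atoms: none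
Why: Williamson etherification should be selective for the 4-OH, which is para to the formyl group and the more acidic phenol, whereas the 6-OH is held in a hydrogen bond to the carbonyl oxygen and is alkylated much more slowly.

Step 3
Reactants: 5 2-fluoro-6-hydroxy-4-(3-methylbut-2-en-1-yloxy)benzaldehyde
Product: 6 2-fluoro-6-(methoxymethoxy)-4-(3-methylbut-2-en-1-yloxy)benzaldehyde
Conditions: MOMCl, i-Pr2NEt, CH2Cl2, 0 °C to rt
Reagents that add atoms: chloromethyl methyl ether (MOMCl), COCCl
Why: O-alkylation of the remaining chelated phenol with the α-chloro ether under amine base gives a MOM acetal that is inert to the oxidant and the enolate chemistry ahead and, unlike a free 5-OH, should not steer the later sigmatropic shift towards C6.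

Step 4
Reactants: 6 2-fluoro-6-(methoxymethoxy)-4-(3-methylbut-2-en-1-yloxy)benzaldehyde
Product: 7 2-fluoro-6-(methoxymethoxy)-4-(3-methylbut-2-en-1-yloxy)benzoic acid
Conditions: NaClO2, NaH2PO4, 2-methyl-2-butene (large excess), t-BuOH–H2O, rt
Reagents that add atoms: sodium chlorite, [Na+].[O-]Cl=O
Why: Pinnick oxidation converts the aldehyde chemoselectively into the acid in a buffered medium that the MOM acetal tolerates, while the excess 2-methyl-2-butene consumes the hypochlorous acid before it can reach the prenyl ether or the arene.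

Step 5
Reactants: 7 2-fluoro-6-(methoxymethoxy)-4-(3-methylbut-2-en-1-yloxy)benzoic acid
Product: 8 1-[2-fluoro-6-(methoxymethoxy)-4-(3-methylbut-2-en-1-yloxy)benzoyl]imidazole
Conditions: CDI, THF, rt; quick cold-water wash in CH2Cl2 to remove imidazole, dried, used at once
Reagents that add atoms: 1,1'-carbonyldiimidazole, O=C(n1ccnc1)n1ccnc1
Why: Carboxyl activation with carbonyldiimidazole gives the acyl imidazole with loss of CO2 under neutral conditions that spare the MOM acetal, and washing out the freed imidazole keeps an N–H acid away from the enolate of step 10.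

Step 6
Reactants: 9 3-bromo-4,5-dihydroxybenzaldehyde
Product: 10 3-bromo-4,5-bis(methoxymethoxy)benzaldehyde
Conditions: MOMCl (2.5 equiv), i-Pr2NEt, CH2Cl2, 0 °C to rt
Reagents that add atoms: chloromethyl methyl ether (MOMCl), COCCl
Why: Double O-alkylation of the catechol with the α-chloro ether masks both phenols as MOM acetals, so that the palladium coupling, the organolithium addition and the enolate step meet no acidic proton.

Step 7
Reactants: 10 3-bromo-4,5-bis(methoxymethoxy)benzaldehyde; 11 tributyl(3-methylbut-2-en-1-yl)stannane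
Product: 12 3,4-bis(methoxymethoxy)-5-(3-methylbut-2-en-1-yl)benzaldehyde
Conditions: Pd(PPh3)4 (5 mol%), DMF, 95 °C
Reagents that add atoms: none
Why: Stille coupling, in which zerovalent palladium inserts into the C–Br bond, the allylic stannane transmetalates and reductive elimination from the less hindered primary terminus of the allyl ligand should give the linear prenyl arene, with aldehyde and MOM acetals untouched.

Step 8
Reactants: 12 3,4-bis(methoxymethoxy)-5-(3-methylbut-2-en-1-yl)benzaldehyde; 13 tributyl[(methoxymethoxy)methyl]stannane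
Product: 15 1-[3,4-bis(methoxymethoxy)-5-(3-methylbut-2-en-1-yl)phenyl]-2-(methoxymethoxy)ethanol (racemic), via (methoxymethoxy)methyllithium 14 (not isolated)
Conditions: 13, n-BuLi, THF, −78 °C; then 12, −78 °C; H2O
Reagents that add atoms: none
Why: Tin–lithium exchange generates the α-alkoxy organolithium 14, which undergoes 1,2-addition to the aldehyde to give the carbinol as a racemate whose only stereocentre is removed by the oxidation that follows.

Step 9
Reactants: 15 1-[3,4-bis(methoxymethoxy)-5-(3-methylbut-2-en-1-yl)phenyl]-2-(methoxymethoxy)ethanol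
Product: 16 1-[3,4-bis(methoxymethoxy)-5-(3-methylbut-2-en-1-yl)phenyl]-2-(methoxymethoxy)ethanone
Conditions: Dess–Martin periodinane, NaHCO3, CH2Cl2, 0 °C to rt
Reagents that add atoms: none
Why: Dess–Martin oxidation of the benzylic secondary alcohol under buffered conditions gives the α-(methoxymethoxy) ketone without touching the MOM acetals or the prenyl alkene.

Step 10
Reactants: 16 1-[3,4-bis(methoxymethoxy)-5-(3-methylbut-2-en-1-yl)phenyl]-2-(methoxymethoxy)ethanone; 8 1-[2-fluoro-6-(methoxymethoxy)-4-(3-methylbut-2-en-1-yloxy)benzoyl]imidazole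
Product: 19 2-[3,4-bis(methoxymethoxy)-5-(3-methylbut-2-en-1-yl)phenyl]-3,5-bis(methoxymethoxy)-7-(3-methylbut-2-en-1-yloxy)-4H-chromen-4-one, via lithium enolate 17 (not isolated), via lithium diketonate 18 (not isolated)
Conditions: LiN(SiMe3)2 (2.3 equiv), THF, −78 °C; then 8, −78 to 0 °C; then DMPU, 65 °C; H2O
Reagents that add atoms: none
Why: LiN(SiMe3)2 turns 16 into the chelated Z lithium enolate 17, which adds through carbon to the acyl imidazole; loss of imidazolide gives the 1,3-diketone (C3–C4 bond), and the second equivalent of base converts it at once into diketonate 18. On warming in the presence of DMPU the enolate oxygen on the ring B side adds to the fluorine-bearing carbon ortho to the C4 carbonyl, and the Meisenheimer-type adduct expels fluoride (O1–C8a bond). The closest known reaction type is the one-pot Claisen condensation of a ketone enolate with a 2-halobenzoyl electrophile followed by intramolecular SNAr, which is established for chromones and flavones. Ring C closes as a six-membered ring by addition–elimination at an sp2 arene carbon, a 6-exo-trig attack when counted on the C8a=C8 bond; no stereocentre is formed. The step needs acylation at carbon and not at oxygen and a single site of displacement: a lithium enolate and an acyl imidazole in THF favour C-acylation (an enol ester formed at oxygen would itself pass its acyl group to the carbon of further enolate), 16 has only one enolisable position, and ring A offers only one leaving group ortho to the carbonyl. The two ring A alkoxy groups are meta to the C–F carbon and so do not deactivate it by resonance, and the MOM acetals and both prenyl units are inert to the amide base.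

Step 11
Reactants: 19 2-[3,4-bis(methoxymethoxy)-5-(3-methylbut-2-en-1-yl)phenyl]-3,5-bis(methoxymethoxy)-7-(3-methylbut-2-en-1-yloxy)-4H-chromen-4-one
Product: 21 7-hydroxy-2-[3,4-bis(methoxymethoxy)-5-(3-methylbut-2-en-1-yl)phenyl]-3,5-bis(methoxymethoxy)-8-(2-methylbut-3-en-2-yl)-4H-chromen-4-one, via C8 dienone 20 (not isolated)
Conditions: Eu(fod)3 [tris(6,6,7,7,8,8,8-heptafluoro-2,2-dimethyl-3,5-octanedionato)europium] (10 mol%), PhCl, 90 °C
Reagents that add atoms: none
Why: Aromatic Claisen rearrangement, in which the trivalent europium Lewis acid binds the C4 carbonyl that is conjugated to O7 through ring A and so loosens the O7–CH2 bond, the [3,3] shift delivers the allyl unit with allylic inversion as a 1,1-dimethylallyl group to C8 (expected to be preferred over C6 because the C7–C8 bond of a 5-O-alkylated chromone has more double-bond character and C6 is flanked by the 5-OMOM group, while the para position C4a is blocked), and dienone 20 tautomerises to the phenol.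

Step 12
Reactants: 21 7-hydroxy-2-[3,4-bis(methoxymethoxy)-5-(3-methylbut-2-en-1-yl)phenyl]-3,5-bis(methoxymethoxy)-8-(2-methylbut-3-en-2-yl)-4H-chromen-4-one
Product: 22 2-[3,4-dihydroxy-5-(3-methylbut-2-en-1-yl)phenyl]-3,5,7-trihydroxy-8-(2-methylbut-3-en-2-yl)-4H-chromen-4-one (target)
Conditions: HCl (1.25 M in MeOH), THF, 0 °C to rt, Ar
Reagents that add atoms: none
Why: Acid-catalysed acetal exchange with methanol removes the four MOM groups as dimethoxymethane, and dilute acid at or below room temperature should spare the prenyl and 1,1-dimethylallyl chains from cyclisation onto the neighbouring phenols.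

Compound list
1 | 5-fluororesorcinol | Oc1cc(O)cc(F)c1 | starting material
2 | N-[(2-fluoro-4,6-dihydroxyphenyl)methylidene]-N-methylmethanaminium chloride (aryl iminium chloride) | C[N+](C)=Cc1c(O)cc(O)cc1F.[Cl-] | intermediate (not isolated)
3 | 2-fluoro-4,6-dihydroxybenzaldehyde | O=Cc1c(O)cc(O)cc1F | intermediate
4 | prenyl bromide (1-bromo-3-methylbut-2-ene) | CC(C)=CCBr | starting material
5 | 2-fluoro-6-hydroxy-4-(3-methylbut-2-en-1-yloxy)benzaldehyde | O=Cc1c(O)cc(OCC=C(C)C)cc1F | intermediate
6 | 2-fluoro-6-(methoxymethoxy)-4-(3-methylbut-2-en-1-yloxy)benzaldehyde | O=Cc1c(F)cc(OCC=C(C)C)cc1OCOC | intermediate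
7 | 2-fluoro-6-(methoxymethoxy)-4-(3-methylbut-2-en-1-yloxy)benzoic acid | OC(=O)c1c(F)cc(OCC=C(C)C)cc1OCOC | intermediate
8 | 1-[2-fluoro-6-(methoxymethoxy)-4-(3-methylbut-2-en-1-yloxy)benzoyl]imidazole | O=C(c1c(F)cc(OCC=C(C)C)cc1OCOC)n1ccnc1 | intermediate
9 | 3-bromo-4,5-dihydroxybenzaldehyde | O=Cc1cc(O)c(O)c(Br)c1 | starting material
10 | 3-bromo-4,5-bis(methoxymethoxy)benzaldehyde | O=Cc1cc(OCOC)c(OCOC)c(Br)c1 | intermediate
11 | tributyl(3-methylbut-2-en-1-yl)stannane | CC(C)=CC[Sn](CCCC)(CCCC)CCCC | starting material
12 | 3,4-bis(methoxymethoxy)-5-(3-methylbut-2-en-1-yl)benzaldehyde | O=Cc1cc(OCOC)c(OCOC)c(CC=C(C)C)c1 | intermediate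
13 | tributyl[(methoxymethoxy)methyl]stannane | CCCC[Sn](CCCC)(CCCC)COCOC | starting material
14 | (methoxymethoxy)methyllithium | [Li]COCOC | intermediate (not isolated)
15 | 1-[3,4-bis(methoxymethoxy)-5-(3-methylbut-2-en-1-yl)phenyl]-2-(methoxymethoxy)ethanol, racemic | COCOCC(O)c1cc(OCOC)c(OCOC)c(CC=C(C)C)c1 | intermediate
16 | 1-[3,4-bis(methoxymethoxy)-5-(3-methylbut-2-en-1-yl)phenyl]-2-(methoxymethoxy)ethanone | COCOCC(=O)c1cc(OCOC)c(OCOC)c(CC=C(C)C)c1 | intermediate
17 | lithium (Z)-enolate of 16 | COCO/C=C(\O[Li])c1cc(OCOC)c(OCOC)c(CC=C(C)C)c1 | intermediate (not isolated)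
18 | lithium enolate of 1-[2-fluoro-6-(methoxymethoxy)-4-(3-methylbut-2-en-1-yloxy)phenyl]-2-(methoxymethoxy)-3-[3,4-bis(methoxymethoxy)-5-(3-methylbut-2-en-1-yl)phenyl]propane-1,3-dione, drawn with the O–Li on the ring B side and cis to the ring A acyl group | [Li]O/C(c1cc(OCOC)c(OCOC)c(CC=C(C)C)c1)=C(/OCOC)C(=O)c1c(F)cc(OCC=C(C)C)cc1OCOC | intermediate (not isolated)
19 | 2-[3,4-bis(methoxymethoxy)-5-(3-methylbut-2-en-1-yl)phenyl]-3,5-bis(methoxymethoxy)-7-(3-methylbut-2-en-1-yloxy)-4H-chromen-4-one | CC(C)=CCOc1cc(OCOC)c2c(=O)c(OCOC)c(-c3cc(OCOC)c(OCOC)c(CC=C(C)C)c3)oc2c1 | intermediate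
20 | 2-[3,4-bis(methoxymethoxy)-5-(3-methylbut-2-en-1-yl)phenyl]-3,5-bis(methoxymethoxy)-8-(2-methylbut-3-en-2-yl)-8H-chromene-4,7-dione, racemic at C8 | C=CC(C)(C)C1C(=O)C=C(OCOC)C2=C1OC(c1cc(OCOC)c(OCOC)c(CC=C(C)C)c1)=C(OCOC)C2=O | intermediate (not isolated)
21 | 7-hydroxy-2-[3,4-bis(methoxymethoxy)-5-(3-methylbut-2-en-1-yl)phenyl]-3,5-bis(methoxymethoxy)-8-(2-methylbut-3-en-2-yl)-4H-chromen-4-one | C=CC(C)(C)c1c(O)cc(OCOC)c2c(=O)c(OCOC)c(-c3cc(OCOC)c(OCOC)c(CC=C(C)C)c3)oc12 | intermediate
22 | 2-[3,4-dihydroxy-5-(3-methylbut-2-en-1-yl)phenyl]-3,5,7-trihydroxy-8-(2-methylbut-3-en-2-yl)-4H-chromen-4-one | C=CC(C)(C)c1c(O)cc(O)c2c(=O)c(O)c(-c3cc(O)c(O)c(CC=C(C)C)c3)oc12 | target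

Total step count: 12 (a ring A branch of five steps, a ring B branch of four steps, then three common steps).
Longest linear sequence: 8 steps (steps 1 to 5, then 10, 11 and 12).

Steps most likely to fail

Step 10. The acyl group may be transferred to the enolate oxygen or to the amide base instead of to carbon, residual imidazole may quench the enolate by proton transfer, and fluoride displacement may be slow because the lithium chelate holds the diketonate oxygen away from C8a on an electron-rich ring A. The fallback sets out from aldehyde 6 and ketone 16 and comes back at 19. Enolate 17 is made as before and added to aldehyde 6 at −78 °C in an aldol addition, which should give 3-[2-fluoro-6-(methoxymethoxy)-4-(3-methylbut-2-en-1-yloxy)phenyl]-3-hydroxy-2-(methoxymethoxy)-1-[3,4-bis(methoxymethoxy)-5-(3-methylbut-2-en-1-yl)phenyl]propan-1-one F1 as a mixture of diastereomers, both centres being lost later. Dess–Martin oxidation should then give the neutral 1-[2-fluoro-6-(methoxymethoxy)-4-(3-methylbut-2-en-1-yloxy)phenyl]-2-(methoxymethoxy)-3-[3,4-bis(methoxymethoxy)-5-(3-methylbut-2-en-1-yl)phenyl]propane-1,3-dione F2. K2CO3 in DMF at 80 °C converts F2 into a potassium diketonate free of the lithium chelate, which closes ring C by displacement of fluoride to give 19. The C3–C4 bond is thus made by aldol addition and oxidation in place of the Claisen condensation, and the ring closure becomes a separate operation.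

Step 11. The allyl unit may migrate to C6 as well as to C8 if the lanthanide chelates the C4 carbonyl and the 5-oxygen, MOM groups may be lost at the Lewis acid, and the freed 7-OH may add to the new vinyl group. The fallback sets out from 19 and comes back at 21. It replaces Lewis-acid catalysis by an uncatalysed thermal shift with trapping of the phenol: 19 is heated in N,N-diethylaniline with Ac2O and NaOAc at about 190 °C, so that the phenol is acetylated as soon as dienone 20 tautomerises. This should give 7-acetoxy-2-[3,4-bis(methoxymethoxy)-5-(3-methylbut-2-en-1-yl)phenyl]-3,5-bis(methoxymethoxy)-8-(2-methylbut-3-en-2-yl)-4H-chromen-4-one F3. K2CO3 in MeOH at 0 °C then removes the acetate and returns 21.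

Step 7. The allyl unit may be transferred through its tertiary end to give the 1,1-dimethylallyl arene, the C–Br bond may be reduced, and coupling next to the ortho MOM ether may be slow. The fallback sets out from 10 and comes back at 12, using polar organometallic alkylation in place of cross-coupling. Aldehyde 10 is converted with HC(OMe)3 and catalytic pyridinium p-toluenesulfonate in MeOH into 1-bromo-5-(dimethoxymethyl)-2,3-bis(methoxymethoxy)benzene F4. Bromine–lithium exchange with n-BuLi in THF at −78 °C gives [5-(dimethoxymethyl)-2,3-bis(methoxymethoxy)phenyl]lithium F5. Alkylation with prenyl bromide 4 in the presence of CuBr·SMe2 should occur at the primary carbon and give 5-(dimethoxymethyl)-1,2-bis(methoxymethoxy)-3-(3-methylbut-2-en-1-yl)benzene F6. Pyridinium p-toluenesulfonate in wet acetone at rt then releases aldehyde 12 with the MOM acetals intact.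

Further compounds
F1 | step 10 | 3-[2-fluoro-6-(methoxymethoxy)-4-(3-methylbut-2-en-1-yloxy)phenyl]-3-hydroxy-2-(methoxymethoxy)-1-[3,4-bis(methoxymethoxy)-5-(3-methylbut-2-en-1-yl)phenyl]propan-1-one (diastereomer mixture) | COCOC(C(O)c1c(F)cc(OCC=C(C)C)cc1OCOC)C(=O)c1cc(OCOC)c(OCOC)c(CC=C(C)C)c1
F2 | step 10 | 1-[2-fluoro-6-(methoxymethoxy)-4-(3-methylbut-2-en-1-yloxy)phenyl]-2-(methoxymethoxy)-3-[3,4-bis(methoxymethoxy)-5-(3-methylbut-2-en-1-yl)phenyl]propane-1,3-dione | COCOC(C(=O)c1c(F)cc(OCC=C(C)C)cc1OCOC)C(=O)c1cc(OCOC)c(OCOC)c(CC=C(C)C)c1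
F3 | step 11 | 7-acetoxy-2-[3,4-bis(methoxymethoxy)-5-(3-methylbut-2-en-1-yl)phenyl]-3,5-bis(methoxymethoxy)-8-(2-methylbut-3-en-2-yl)-4H-chromen-4-one | CC(=O)Oc1cc(OCOC)c2c(=O)c(OCOC)c(-c3cc(OCOC)c(OCOC)c(CC=C(C)C)c3)oc2c1C(C)(C)C=C
F4 | step 7 | 1-bromo-5-(dimethoxymethyl)-2,3-bis(methoxymethoxy)benzene | COC(OC)c1cc(OCOC)c(OCOC)c(Br)c1
F5 | step 7 | [5-(dimethoxymethyl)-2,3-bis(methoxymethoxy)phenyl]lithium | COC(OC)c1cc(OCOC)c(OCOC)c([Li])c1
F6 | step 7 | 5-(dimethoxymethyl)-1,2-bis(methoxymethoxy)-3-(3-methylbut-2-en-1-yl)benzene | COC(OC)c1cc(OCOC)c(OCOC)c(CC=C(C)C)c1
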